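**Assumption:** the target is read as the (5S)-butenolide with an all-E triene, exactly as the SMILES gives it. The route is a paper design from known reaction classes and has not been run.

## Retrosynthetic overview

1. The butenolide is the only ring that is built, and it is built last, by Dieckmann cyclisation of an (S)-α-propanoyloxy ester. Both furan rings are bought.
2. The triene is cut between C3' and C4' (Suzuki–Miyaura) into an east (E)-alkenyl boronate and a west (E,E)-dienyl iodide.
3. East: the boronate comes from cross-metathesis of an isopropenyl group with vinyl-Bpin. The stereocentre comes from an (S)-BINOL/titanium-catalysed glyoxylate-ene reaction of 2-methylpropene.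
4. West: the dienyl iodide comes from Takai olefination of an enal, made by Wittig reaction of an arylpropanal, made by Heck arylation of allyl alcohol.
5. Bis-furan: furan-3-yllithium adds to 4-bromofuran-2-carbaldehyde, and the carbinol is then deoxygenated.

## Route

**Step 1**
Reactants: 1 2-methylpropene (isobutylene); 2 ethyl glyoxylate (freshly distilled)
Product: 3 ethyl (2S)-2-hydroxy-4-methylpent-4-enoate
Conditions: (S)-BINOL (10 mol%), TiCl2(OiPr)2 (10 mol%), 4 Å MS, CH2Cl2, −30 °C
Reagents that add atoms: none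
Why: Mikami catalytic asymmetric glyoxylate-ene reaction; the (S)-BINOL titanium complex blocks one face of the bound glyoxylate, so the ene transfer gives the (S)-α-hydroxy ester (about 95% ee expected, the (R)-ligand being known to give the (R)-ester).

**Step 2**
Reactants: 3 ethyl (2S)-2-hydroxy-4-methylpent-4-enoate
Product: 4 ethyl (2S)-4-methyl-2-(propanoyloxy)pent-4-enoate
Conditions: (EtCO)2O, Et3N, DMAP (cat.), CH2Cl2, 0 °C → rt
Reagents that add atoms: propionic anhydride CCC(=O)OC(=O)CC
Why: DMAP-catalysed O-acylation of the secondary alcohol, which installs the three carbons of the future C2/C3/3-methyl unit without touching the stereocentre.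

**Step 3**
Reactants: 4 ethyl (2S)-4-methyl-2-(propanoyloxy)pent-4-enoate
Product: 5 ethyl (2S,4E)-4-methyl-2-(propanoyloxy)-5-(4,4,5,5-tetramethyl-1,3,2-dioxaborolan-2-yl)pent-4-enoate
Conditions: vinylboronic acid pinacol ester (3 equiv), second-generation Grubbs catalyst RuCl2(=CHPh)(PCy3)(H2IMes) (5 mol%), CH2Cl2, 40 °C
Reagents that add atoms: vinylboronic acid pinacol ester C=CB1OC(C)(C)C(C)(C)O1
Why: olefin cross-metathesis of a 1,1-disubstituted alkene with a vinyl boronate, driven by loss of ethene; the bulky boronate ends trans to the larger CH2 substituent, so the trisubstituted alkene is E.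

**Step 4**
Reactants: 6 3-bromofuran; 7 4-bromofuran-2-carbaldehyde
Product: 10 (4-bromofuran-2-yl)(furan-3-yl)methanol (racemic), via furan-3-yllithium 8 (not isolated), via lithium alkoxide 9 (not isolated)
Conditions: n-BuLi (1.05 equiv), THF, −78 °C; then 7, −78 °C; then H2O
Reagents that add atoms: none
Why: bromine–lithium exchange followed by 1,2-addition to the aldehyde; at −78 °C the 3-lithiofuran does not isomerise and adds to the formyl group faster than it exchanges with the ring bromide of 7 (the carbinol centre is racemic and is removed in step 5).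

**Step 5**
Reactants: 10 (4-bromofuran-2-yl)(furan-3-yl)methanol
Product: 11 4-bromo-2-(furan-3-ylmethyl)furan
Conditions: Et3SiH (3 equiv), CF3CO2H (5 equiv), CH2Cl2, −20 → 0 °C
Reagents that add atoms: none
Why: ionic hydrogenation; the carbinol flanked by two furans ionises readily in acid and the silane delivers hydride to that carbon, while the ring bromide is inert.

**Step 6**
Reactants: 11 4-bromo-2-(furan-3-ylmethyl)furan
Product: 13 3-[5-(furan-3-ylmethyl)furan-3-yl]propanal, via enol 12 (not isolated)
Conditions: allyl alcohol (2 equiv), Pd(OAc)2 (5 mol%), Bu4NCl (1 equiv), NaHCO3 (2.5 equiv), DMF, 80 °C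
Reagents that add atoms: allyl alcohol C=CCO
Why: Heck reaction under Jeffery conditions; the furyl–palladium species adds to the terminal alkene carbon, β-hydride elimination toward the carbinol gives an enol, and the enol tautomerises to the 3-arylpropanal.

**Step 7**
Reactants: 13 3-[5-(furan-3-ylmethyl)furan-3-yl]propanal
Product: 14 (2E)-5-[5-(furan-3-ylmethyl)furan-3-yl]-2-methylpent-2-enal
Conditions: Ph3P=C(CH3)CHO (1.3 equiv), toluene, 90 °C
Reagents that add atoms: 2-(triphenylphosphoranylidene)propanal CC(C=O)=P(c1ccccc1)(c1ccccc1)c1ccccc1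
Why: Wittig olefination with a stabilised ylide, which gives the (E)-trisubstituted enal (typically above 95:5) and reacts with the aliphatic aldehyde much faster than with the enal product.

**Step 8**
Reactants: 14 (2E)-5-[5-(furan-3-ylmethyl)furan-3-yl]-2-methylpent-2-enal
Product: 15 2-(furan-3-ylmethyl)-4-[(3E,5E)-6-iodo-4-methylhexa-3,5-dien-1-yl]furan
Conditions: CrCl2 (8 equiv), CHI3 (2.5 equiv), THF/1,4-dioxane (1:6), 0 °C → rt, dark
Reagents that add atoms: iodoform IC(I)I
Why: Takai olefination; the geminal dichromium reagent adds to the aldehyde and eliminates to the (E)-vinyl iodide, leaving the existing trisubstituted alkene unchanged.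

**Step 9**
Reactants: 5 ethyl (2S,4E)-4-methyl-2-(propanoyloxy)-5-(4,4,5,5-tetramethyl-1,3,2-dioxaborolan-2-yl)pent-4-enoate; 15 2-(furan-3-ylmethyl)-4-[(3E,5E)-6-iodo-4-methylhexa-3,5-dien-1-yl]furan
Product: 16 ethyl (2S,4E,6E,8E)-11-[5-(furan-3-ylmethyl)furan-3-yl]-4,8-dimethyl-2-(propanoyloxy)undeca-4,6,8-trienoate
Conditions: Pd(dppf)Cl2 (5 mol%), K3PO4 (3 equiv, 2 M aq.), THF, rt, degassed, dark; 5 in 1.2-fold excess
Reagents that add atoms: none
Why: Suzuki–Miyaura coupling of an alkenyl boronate with a dienyl iodide (oxidative addition of zerovalent palladium into the C–I bond), with retention at both alkenes, so the all-E triene results; phosphate base at room temperature is chosen to spare the acyloxy ester.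

**Step 10**
Reactants: 16 ethyl (2S,4E,6E,8E)-11-[5-(furan-3-ylmethyl)furan-3-yl]-4,8-dimethyl-2-(propanoyloxy)undeca-4,6,8-trienoate
Product: 18 (5S)-5-[(2E,4E,6E)-9-[5-(furan-3-ylmethyl)furan-3-yl]-2,6-dimethylnona-2,4,6-trien-1-yl]-4-hydroxy-3-methylfuran-2(5H)-one, via lithium tetronate 17 (not isolated)
Conditions: LiN(SiMe3)2 (3 equiv), THF, −78 → 0 °C; then cold 0.5 M HCl to pH 3
Reagents that add atoms: none
Why: Dieckmann cyclisation; the propanoate enolate attacks the ethyl ester and expels ethoxide to give the tetronate, and the O-bearing α-carbon is not enolised under these kinetic conditions (as with O-acyl lactates), so the S configuration from step 1 is carried into C5.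

## Compound list

1 | 2-methylpropene | CC(C)=C | starting material
2 | ethyl glyoxylate | CCOC(=O)C=O | starting material
3 | ethyl (2S)-2-hydroxy-4-methylpent-4-enoate | CCOC(=O)[C@@H](O)CC(C)=C | intermediate
4 | ethyl (2S)-4-methyl-2-(propanoyloxy)pent-4-enoate | CCOC(=O)[C@@H](OC(=O)CC)CC(C)=C | intermediate
5 | ethyl (2S,4E)-4-methyl-2-(propanoyloxy)-5-(4,4,5,5-tetramethyl-1,3,2-dioxaborolan-2-yl)pent-4-enoate | CCOC(=O)[C@@H](OC(=O)CC)C/C(C)=C/B1OC(C)(C)C(C)(C)O1 | intermediate
6 | 3-bromofuran | Brc1ccoc1 | starting material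
7 | 4-bromofuran-2-carbaldehyde | O=Cc1cc(Br)co1 | starting material
8 | furan-3-yllithium | [Li]c1ccoc1 | intermediate (not isolated)
9 | lithium (4-bromofuran-2-yl)(furan-3-yl)methanolate | [Li+].[O-]C(c1ccoc1)c1cc(Br)co1 | intermediate (not isolated)
10 | (4-bromofuran-2-yl)(furan-3-yl)methanol, racemic | OC(c1ccoc1)c1cc(Br)co1 | intermediate
11 | 4-bromo-2-(furan-3-ylmethyl)furan | Brc1coc(Cc2ccoc2)c1 | intermediate
12 | 3-[5-(furan-3-ylmethyl)furan-3-yl]prop-1-en-1-ol (enol) | OC=CCc1coc(Cc2ccoc2)c1 | intermediate (not isolated)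
13 | 3-[5-(furan-3-ylmethyl)furan-3-yl]propanal | O=CCCc1coc(Cc2ccoc2)c1 | intermediate
14 | (2E)-5-[5-(furan-3-ylmethyl)furan-3-yl]-2-methylpent-2-enal | O=C/C(C)=C/CCc1coc(Cc2ccoc2)c1 | intermediate
15 | 2-(furan-3-ylmethyl)-4-[(3E,5E)-6-iodo-4-methylhexa-3,5-dien-1-yl]furan | I/C=C/C(C)=C/CCc1coc(Cc2ccoc2)c1 | intermediate
16 | ethyl (2S,4E,6E,8E)-11-[5-(furan-3-ylmethyl)furan-3-yl]-4,8-dimethyl-2-(propanoyloxy)undeca-4,6,8-trienoate | CCOC(=O)[C@@H](OC(=O)CC)C/C(C)=C/C=C/C(C)=C/CCc1coc(Cc2ccoc2)c1 | intermediate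
17 | lithium tetronate (C4 enolate, lithium salt) of 18 | [Li+].CC1=C([O-])[C@H](C/C(C)=C/C=C/C(C)=C/CCc2coc(Cc3ccoc3)c2)OC1=O | intermediate (not isolated)
18 | (5S)-5-[(2E,4E,6E)-9-[5-(furan-3-ylmethyl)furan-3-yl]-2,6-dimethylnona-2,4,6-trien-1-yl]-4-hydroxy-3-methylfuran-2(5H)-one | CC1=C(O)[C@H](C/C(C)=C/C=C/C(C)=C/CCc2coc(Cc3ccoc3)c2)OC1=O | target

## Step count and risks

Total step count: 10 (east branch steps 1–3, west branch steps 4–8, union steps 9–10).
Longest linear sequence: 7 steps (steps 4 to 10, from 3-bromofuran and 4-bromofuran-2-carbaldehyde).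

**Step 6 (Heck arylation of allyl alcohol).** The electron-rich 3-bromofuran type bromide adds slowly to palladium, and at 80 °C the free furan α-positions can be arylated and some branched aldehyde can form. The fallback sets out from 11 and comes back at 13. A Negishi coupling of 11 with (3-ethoxy-3-oxopropyl)zinc bromide, BrZnCH2CH2CO2Et (Pd(OAc)2, SPhos, THF, 50 °C), gives ethyl 3-[5-(furan-3-ylmethyl)furan-3-yl]propanoate F1. Reduction of F1 with i-Bu2AlH (1.05 equiv, CH2Cl2, −78 °C) passes through the diisobutylaluminium hemiacetal F2, which releases aldehyde 13 on aqueous work-up.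

**Step 8 (Takai olefination of the enal).** E/Z mixtures at the new alkene are hard to separate at the dienyl iodide stage, and the large excess of chromium salts may harm the furans. The fallback sets out from 14 and comes back at 15. Ohira–Bestmann homologation of 14 (dimethyl (1-diazo-2-oxopropyl)phosphonate, K2CO3, MeOH, 0 °C → rt) gives 2-(furan-3-ylmethyl)-4-[(3E)-4-methylhex-3-en-5-yn-1-yl]furan F3. Hydrozirconation of F3 with Cp2Zr(H)Cl (THF, rt) gives the (E,E)-dienylzirconocene chloride F4, which is not isolated and is cleaved with I2 at 0 °C to iodide 15 as a single alkene isomer.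

**Step 9 (Suzuki–Miyaura coupling beside an α-acyloxy ester).** Aqueous base may cleave the propanoate or the ethyl ester before the coupling is complete. The fallback sets out from 5 and comes back at 18, with the ring closed before the coupling so that only a base-stable tetronate meets the aqueous base. Treatment of 5 with LiN(SiMe3)2 (3 equiv, THF, −78 → 0 °C) gives the lithium tetronate of the boronate F5, and acidification to pH 3 gives (5S)-4-hydroxy-3-methyl-5-[(2E)-2-methyl-3-(4,4,5,5-tetramethyl-1,3,2-dioxaborolan-2-yl)prop-2-en-1-yl]furan-2(5H)-one F6. Coupling of F6 with iodide 15 (Pd(dppf)Cl2, K3PO4 4 equiv, THF/H2O, rt) gives the potassium tetronate of the target F7, and acidification to pH 3 gives 18.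

## Further compounds

F1 | step 6 | ethyl 3-[5-(furan-3-ylmethyl)furan-3-yl]propanoate | CCOC(=O)CCc1coc(Cc2ccoc2)c1
F2 | step 6 | diisobutylaluminium hemiacetal of F1, [1-ethoxy-3-[5-(furan-3-ylmethyl)furan-3-yl]propoxy]bis(2-methylpropyl)aluminium | CCOC(CCc1coc(Cc2ccoc2)c1)O[Al](CC(C)C)CC(C)C
F3 | step 8 | 2-(furan-3-ylmethyl)-4-[(3E)-4-methylhex-3-en-5-yn-1-yl]furan | C#C/C(C)=C/CCc1coc(Cc2ccoc2)c1
F4 | step 8 | chloro[(1E,3E)-6-[5-(furan-3-ylmethyl)furan-3-yl]-3-methylhexa-1,3-dien-1-yl]bis(cyclopentadienyl)zirconium | Cl[Zr](/C=C/C(C)=C/CCc1coc(Cc2ccoc2)c1)(C1C=CC=C1)C1C=CC=C1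
F5 | step 9 | lithium tetronate (C4 enolate, lithium salt) of F6 | [Li+].CC1=C([O-])[C@H](C/C(C)=C/B2OC(C)(C)C(C)(C)O2)OC1=O
F6 | step 9 | (5S)-4-hydroxy-3-methyl-5-[(2E)-2-methyl-3-(4,4,5,5-tetramethyl-1,3,2-dioxaborolan-2-yl)prop-2-en-1-yl]furan-2(5H)-one | CC1=C(O)[C@H](C/C(C)=C/B2OC(C)(C)C(C)(C)O2)OC1=O
F7 | step 9 | potassium tetronate (C4 enolate, potassium salt) of 18 | [K+].CC1=C([O-])[C@H](C/C(C)=C/C=C/C(C)=C/CCc2coc(Cc3ccoc3)c2)OC1=O
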